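**Retrosynthetic overview**
1. The strategy rests on the acyclic all-E triene C4=C5–C6=C7–C8=C9 of the C12 ether chain. Its last bond, C8=C9, ties dienyl carbon C8 to C9, which carries only the propyl tail C10–C12, so it is cut into a C1–C8 (2E,4E)-dienal and a butyl 1-phenyltetrazol-5-yl sulfone (Julia–Kocienski).
2. The dienal goes back through C4=C5 (vinylogous Horner–Wadsworth–Emmons) and the C1–O ether bond (Williamson) to (R)-solketal, which supplies the only stereocentre, glycerol C2.
3. The C2–O aroyl bond is made after the triene: ketal off, primary O-silylation, Steglich esterification with O-silylated 4-hydroxybenzoic acid, and buffered fluoride last so that the 2-O-acyl group stays in place.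
4. No ring is formed at any stage: the benzene ring is bought, and the dioxolane ring of solketal is only a protecting group that is opened in the endgame.

Key step: step 8

Remark: chain atoms are numbered C1 (OCH2) to C12 (CH3), and TBS means tert-butyldimethylsilyl. From the key step onward all material is assumed to be handled under argon and away from light, because conjugated trienes isomerise and autoxidise.

**Step 1**
Reactants: 1 (R)-solketal (2,3-O-isopropylidene-sn-glycerol); 2 5-bromopent-1-ene
Product: 4 1-O-(pent-4-enyl)-2,3-O-isopropylidene-sn-glycerol, via sodium alkoxide 3 (not isolated)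
Conditions: NaH (1.2 equiv), DMF, 0 °C; then 2 (1.2 equiv), Bu4NI (cat.), 0 °C → rt
Reagents that add atoms: none
Why: Williamson ether synthesis, in which the primary alkoxide 3 displaces bromide from an unhindered primary carbon by SN2, the ketal is inert to base, and the glycerol C2 centre bought with 1 is not touched.

**Step 2**
Reactants: 4 1-O-(pent-4-enyl)-2,3-O-isopropylidene-sn-glycerol
Product: 6 1-O-(4-oxobutyl)-2,3-O-isopropylidene-sn-glycerol, via secondary ozonide 5 (not isolated)
Conditions: O3, CH2Cl2, −78 °C; then PPh3 (1.1 equiv), −78 °C → rt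
Reagents that add atoms: ozone, [O-][O+]=O
Why: Ozonolysis with reductive work-up, in which ozone adds to the only C=C bond and the resulting ozonide 5 is reduced by PPh3 under acid-free conditions, so the ketal and the ether link survive and C4 emerges as the aldehyde.

**Step 3**
Reactants: 6 1-O-(4-oxobutyl)-2,3-O-isopropylidene-sn-glycerol; 7 triethyl (E)-4-phosphonocrotonate
Product: 9 ethyl (2E,4E)-8-{[(4R)-2,2-dimethyl-1,3-dioxolan-4-yl]methoxy}octa-2,4-dienoate, via lithiated phosphonate 8 (not isolated)
Conditions: 7 (1.3 equiv), LiN(SiMe3)2 (1.25 equiv), THF, −78 °C; then 6, −78 → 0 °C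
Reagents that add atoms: none
Why: Vinylogous Horner–Wadsworth–Emmons olefination, in which the delocalised anion 8 reacts through the carbon next to phosphorus and the reversible addition of this stabilised anion funnels to the E alkene at C4=C5, while the crotonate double bond (C6=C7) keeps its E geometry.

**Step 4**
Reactants: 9 ethyl (2E,4E)-8-{[(4R)-2,2-dimethyl-1,3-dioxolan-4-yl]methoxy}octa-2,4-dienoate
Product: 10 1-O-[(4E,6E)-8-hydroxyocta-4,6-dienyl]-2,3-O-isopropylidene-sn-glycerol
Conditions: i-Bu2AlH (2.3 equiv), CH2Cl2, −78 °C; aq. KNaC4H4O6 work-up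
Reagents that add atoms: none
Why: 1,2-Reduction of a conjugated ester with a neutral aluminium hydride, which delivers two hydrides to the carbonyl carbon without conjugate reduction and does not open the dioxolane at −78 °C.

**Step 5**
Reactants: 10 1-O-[(4E,6E)-8-hydroxyocta-4,6-dienyl]-2,3-O-isopropylidene-sn-glycerol
Product: 11 1-O-[(4E,6E)-8-oxoocta-4,6-dienyl]-2,3-O-isopropylidene-sn-glycerol
Conditions: activated MnO2 (15 equiv), CH2Cl2, rt
Reagents that add atoms: none
Why: Chemoselective allylic alcohol oxidation on MnO2, a neutral heterogeneous oxidant that stops at the aldehyde and leaves the diene geometry, the ether and the ketal alone.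

**Step 6**
Reactants: 12 1-phenyl-1H-tetrazole-5-thiol; 13 1-bromobutane
Product: 14 5-(butylsulfanyl)-1-phenyl-1H-tetrazole
Conditions: K2CO3 (1.5 equiv), acetone, reflux
Reagents that add atoms: none
Why: S-alkylation by SN2, since the soft thiolate of 12 attacks a primary bromide through sulfur rather than nitrogen.

**Step 7**
Reactants: 14 5-(butylsulfanyl)-1-phenyl-1H-tetrazole
Product: 15 5-(butylsulfonyl)-1-phenyl-1H-tetrazole
Conditions: 30% aq. H2O2 (6 equiv), (NH4)6Mo7O24·4H2O (0.1 equiv), EtOH, 0 °C → rt
Reagents that add atoms: hydrogen peroxide, OO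
Why: Molybdate-catalysed peroxide oxidation of a sulfide to the sulfone by two oxygen transfers to sulfur, with the electron-poor tetrazole ring left unoxidised.

**Step 8**
Reactants: 11 1-O-[(4E,6E)-8-oxoocta-4,6-dienyl]-2,3-O-isopropylidene-sn-glycerol; 15 5-(butylsulfonyl)-1-phenyl-1H-tetrazole
Product: 18 1-O-[(4E,6E,8E)-dodeca-4,6,8-trienyl]-2,3-O-isopropylidene-sn-glycerol, via potassiated sulfone 16 (not isolated), via alkoxide adduct 17 (not isolated)
Conditions: 15 (1.3 equiv), KN(SiMe3)2 (1.2 equiv), DME, −55 °C, 30 min; then 11 (1.0 equiv) in DME, dropwise, −55 °C → rt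
Reagents that add atoms: none
Why: This is a Julia–Kocienski olefination, the known reaction of unbranched alkyl 1-phenyltetrazol-5-yl sulfones with conjugated aldehydes: carbanion 16 adds to the formyl carbon C8 of 11 to give alkoxide 17, the tetrazole shifts from sulfur to oxygen in a Smiles rearrangement, and antiperiplanar loss of SO2 and 1-phenyltetrazol-5-olate leaves the C8=C9 double bond. No ring closes and no lasting stereocentre arises, since the two new centres of 17 disappear in the elimination and serve only to relay the alkene geometry. The selectivity needed is E at C8=C9; it comes from the kinetic preference of the bulky, weakly coordinated potassium sulfonyl anion in DME for the anti adduct, and with a dienal any syn adduct can revert or collapse through a dienyl-stabilised open zwitterion that also ends in the E alkene. The C3 methylene of 11 is vinylogously acidic even though the formyl group has no enolisable neighbour, so 15 is metalated completely with a slight deficit of base before 11 is added slowly in the cold, which keeps free amide away from the aldehyde. C4=C5, C6=C7, the ether, the dioxolane and glycerol C2 are inert to these conditions.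

**Step 9**
Reactants: 18 1-O-[(4E,6E,8E)-dodeca-4,6,8-trienyl]-2,3-O-isopropylidene-sn-glycerol
Product: 19 1-O-[(4E,6E,8E)-dodeca-4,6,8-trienyl]-sn-glycerol
Conditions: AcOH–H2O–THF (3:1:1), 40 °C, argon, dark
Reagents that add atoms: none
Why: Acid-catalysed ketal hydrolysis, in which acetic acid is strong enough to ionise the ketal carbon but too weak to protonate the triene, and only bonds to the ketal carbon break, so C2 keeps its configuration (now S by priority rules).

**Step 10**
Reactants: 19 1-O-[(4E,6E,8E)-dodeca-4,6,8-trienyl]-sn-glycerol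
Product: 20 3-O-(tert-butyldimethylsilyl)-1-O-[(4E,6E,8E)-dodeca-4,6,8-trienyl]-sn-glycerol
Conditions: t-BuMe2SiCl (1.05 equiv), imidazole (2 equiv), CH2Cl2, 0 °C
Reagents that add atoms: tert-butyldimethylsilyl chloride, CC(C)(C)[Si](C)(C)Cl
Why: Sterically controlled regioselective silylation, in which the bulky silyl chloride takes the primary hydroxyl of the 1,2-diol well ahead of the flanked secondary one.

**Step 11**
Reactants: 21 4-hydroxybenzoic acid
Product: 23 4-(tert-butyldimethylsilyloxy)benzoic acid, via silyl ester 22 (not isolated)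
Conditions: t-BuMe2SiCl (2.5 equiv), imidazole (5 equiv), DMF, rt; then AcOH–H2O–THF (3:1:1), rt
Reagents that add atoms: tert-butyldimethylsilyl chloride, CC(C)(C)[Si](C)(C)Cl
Why: Exhaustive silylation followed by selective solvolysis, which relies on the silyl ester being far more labile to aqueous acid than the aryl silyl ether.

**Step 12**
Reactants: 20 3-O-(tert-butyldimethylsilyl)-1-O-[(4E,6E,8E)-dodeca-4,6,8-trienyl]-sn-glycerol; 23 4-(tert-butyldimethylsilyloxy)benzoic acid
Product: 24 2-O-[4-(tert-butyldimethylsilyloxy)benzoyl]-3-O-(tert-butyldimethylsilyl)-1-O-[(4E,6E,8E)-dodeca-4,6,8-trienyl]-sn-glycerol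
Conditions: 23 (1.3 equiv), i-PrN=C=N-i-Pr (1.5 equiv), 4-(dimethylamino)pyridine (0.5 equiv), CH2Cl2, 0 °C → rt
Reagents that add atoms: none
Why: Steglich esterification, in which carbodiimide activation and acyl transfer by 4-(dimethylamino)pyridine acylate the secondary hydroxyl on oxygen, so the C2–O bond is kept with retention, and the nearly neutral medium spares the triene and does not shift the silyl group.

**Step 13**
Reactants: 24 2-O-[4-(tert-butyldimethylsilyloxy)benzoyl]-3-O-(tert-butyldimethylsilyl)-1-O-[(4E,6E,8E)-dodeca-4,6,8-trienyl]-sn-glycerol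
Product: 25 1-O-[(4E,6E,8E)-dodeca-4,6,8-trienyl]-2-O-(4-hydroxybenzoyl)-sn-glycerol
Conditions: Bu4NF (3 equiv), AcOH (3.3 equiv), THF, 0 °C → rt; pH 5 buffer work-up
Reagents that add atoms: none
Why: Fluoride-induced desilylation of both Si–O bonds, in which acetic acid protonates the alkoxide and phenoxide as they are released and so shuts off the base-induced 2→3 acyl shift, helped by the poor electrophilicity of the electron-rich aroyl carbonyl, while C2 is untouched and the (S) target results.

**Compound list**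
1 | (R)-solketal, (R)-(2,2-dimethyl-1,3-dioxolan-4-yl)methanol, 2,3-O-isopropylidene-sn-glycerol | OC[C@H](CO1)OC1(C)C | starting material
2 | 5-bromopent-1-ene | C=CCCCBr | starting material
3 | sodium alkoxide of 1 | [Na+].[O-]C[C@H](CO1)OC1(C)C | intermediate
4 | 1-O-(pent-4-enyl)-2,3-O-isopropylidene-sn-glycerol, (R) | C=CCCCOC[C@H](CO1)OC1(C)C | intermediate
5 | secondary ozonide of 4 (3-substituted 1,2,4-trioxolane, both epimers at the trioxolane carbon) | C1OC(OO1)CCCOC[C@H](CO2)OC2(C)C | intermediate
6 | 1-O-(4-oxobutyl)-2,3-O-isopropylidene-sn-glycerol, (R) | O=CCCCOC[C@H](CO1)OC1(C)C | intermediate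
7 | triethyl (E)-4-phosphonocrotonate | CCOC(=O)/C=C/CP(=O)(OCC)OCC | starting material
8 | lithium salt of 7 (carbanion next to phosphorus) | [Li+].CCOC(=O)/C=C/[CH-]P(=O)(OCC)OCC | intermediate
9 | ethyl (2E,4E)-8-{[(4R)-2,2-dimethyl-1,3-dioxolan-4-yl]methoxy}octa-2,4-dienoate | CCOC(=O)/C=C/C=C/CCCOC[C@H](CO1)OC1(C)C | intermediate
10 | 1-O-[(4E,6E)-8-hydroxyocta-4,6-dienyl]-2,3-O-isopropylidene-sn-glycerol, (R) | OC/C=C/C=C/CCCOC[C@H](CO1)OC1(C)C | intermediate
11 | 1-O-[(4E,6E)-8-oxoocta-4,6-dienyl]-2,3-O-isopropylidene-sn-glycerol, (R) | O=C/C=C/C=C/CCCOC[C@H](CO1)OC1(C)C | intermediate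
12 | 1-phenyl-1H-tetrazole-5-thiol | Sc1nnnn1-c1ccccc1 | starting material
13 | 1-bromobutane | CCCCBr | starting material
14 | 5-(butylsulfanyl)-1-phenyl-1H-tetrazole | CCCCSc1nnnn1-c1ccccc1 | intermediate
15 | 5-(butylsulfonyl)-1-phenyl-1H-tetrazole | CCCCS(=O)(=O)c1nnnn1-c1ccccc1 | intermediate
16 | potassium salt of 15 (carbanion next to sulfur) | [K+].CCC[CH-]S(=O)(=O)c1nnnn1-c1ccccc1 | intermediate
17 | potassium beta-alkoxy sulfone from 16 and 11 (two transient centres at C8 and C9, anti pair favoured, drawn without configuration) | [K+].CCCC(C([O-])/C=C/C=C/CCCOC[C@H](CO1)OC1(C)C)S(=O)(=O)c2nnnn2-c3ccccc3 | intermediate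
18 | 1-O-[(4E,6E,8E)-dodeca-4,6,8-trienyl]-2,3-O-isopropylidene-sn-glycerol, (R) | CCC/C=C/C=C/C=C/CCCOC[C@H](CO1)OC1(C)C | intermediate
19 | 1-O-[(4E,6E,8E)-dodeca-4,6,8-trienyl]-sn-glycerol, (S) | CCC/C=C/C=C/C=C/CCCOC[C@H](CO)O | intermediate
20 | 3-O-(tert-butyldimethylsilyl)-1-O-[(4E,6E,8E)-dodeca-4,6,8-trienyl]-sn-glycerol, (R) by priority change only | CCC/C=C/C=C/C=C/CCCOC[C@H](CO[Si](C)(C)C(C)(C)C)O | intermediate
21 | 4-hydroxybenzoic acid | OC(=O)c1ccc(O)cc1 | starting material
22 | tert-butyldimethylsilyl 4-(tert-butyldimethylsilyloxy)benzoate | CC(C)(C)[Si](C)(C)OC(=O)c1ccc(O[Si](C)(C)C(C)(C)C)cc1 | intermediate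
23 | 4-(tert-butyldimethylsilyloxy)benzoic acid | OC(=O)c1ccc(O[Si](C)(C)C(C)(C)C)cc1 | intermediate
24 | 2-O-[4-(tert-butyldimethylsilyloxy)benzoyl]-3-O-(tert-butyldimethylsilyl)-1-O-[(4E,6E,8E)-dodeca-4,6,8-trienyl]-sn-glycerol, (R) | CCC/C=C/C=C/C=C/CCCOC[C@H](CO[Si](C)(C)C(C)(C)C)OC(=O)c1ccc(O[Si](C)(C)C(C)(C)C)cc1 | intermediate
25 | 1-O-[(4E,6E,8E)-dodeca-4,6,8-trienyl]-2-O-(4-hydroxybenzoyl)-sn-glycerol, (S) | CCC/C=C/C=C/C=C/CCCOC[C@H](CO)OC(=O)c1ccc(O)cc1 | target

**Step count**
Total step count: 13.
Longest linear sequence: 10 (steps 1, 2, 3, 4, 5, 8, 9, 10, 12, 13).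

**Steps most likely to fail**

Step 8. The E selectivity at C8=C9 may erode, and the sulfonyl anion may deprotonate the dienal vinylogously at C3, which would stall the addition.
- The fallback reverses the polarity of the same bond and uses a phosphonate instead of a sulfone. It sets out from 10 and comes back at 18.
- Appel bromination of 10 (CBr4, PPh3, CH2Cl2, 0 °C) should give 1-O-[(4E,6E)-8-bromoocta-4,6-dienyl]-2,3-O-isopropylidene-sn-glycerol F1.
- A Michaelis–Arbuzov reaction with P(OEt)3 (neat, 110 °C) converts it into diethyl [(2E,4E)-8-{[(4R)-2,2-dimethyl-1,3-dioxolan-4-yl]methoxy}octa-2,4-dienyl]phosphonate F2.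
- The lithium anion of the phosphonate (LiN(SiMe3)2, THF, −78 °C) is condensed with butanal in an E-favouring Horner–Wadsworth–Emmons olefination to give 18. No base-sensitive dienal is then exposed to a carbanion.

Step 13. The acyl group may shift from O2 to O3 once the primary hydroxyl is free, and the primary silyl ether may cleave only slowly under buffered fluoride, which lengthens the exposure.
- The fallback replaces the primary silyl ether by an enzyme-labile acetate, so that the last step runs in a neutral medium. It sets out from 19 and comes back at 25.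
- Immobilised Candida antarctica lipase B with vinyl acetate in t-BuOMe at rt should acetylate only the primary hydroxyl, giving 3-O-acetyl-1-O-[(4E,6E,8E)-dodeca-4,6,8-trienyl]-sn-glycerol F3.
- Steglich esterification with 23 under the conditions of step 12 gives 3-O-acetyl-2-O-[4-(tert-butyldimethylsilyloxy)benzoyl]-1-O-[(4E,6E,8E)-dodeca-4,6,8-trienyl]-sn-glycerol F4.
- Bu4NF/AcOH in THF at 0 °C removes the labile aryl silyl ether while no free hydroxyl sits next to the ester, giving 3-O-acetyl-1-O-[(4E,6E,8E)-dodeca-4,6,8-trienyl]-2-O-(4-hydroxybenzoyl)-sn-glycerol F5.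
- Ethanolysis of the primary acetate with the same lipase (EtOH, t-BuOMe, rt) then gives 25. The enzyme is selective for primary positions and is a poor catalyst for benzoate cleavage.

Step 3. Control of the E geometry at the new C4=C5 bond may be incomplete, the ambident anion may attack through the carbon next to the ester, and the enolisable aldehyde may self-condense.
- The fallback builds the diene by two separate two-carbon homologations. It sets out from 6 and comes back at 9.
- Wittig reaction of 6 with Ph3P=CHCO2Et (CH2Cl2, rt) should give ethyl (E)-6-{[(4R)-2,2-dimethyl-1,3-dioxolan-4-yl]methoxy}hex-2-enoate F6.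
- Reduction with i-Bu2AlH (CH2Cl2, −78 °C) gives (E)-6-{[(4R)-2,2-dimethyl-1,3-dioxolan-4-yl]methoxy}hex-2-en-1-ol F7.
- Oxidation with MnO2 (CH2Cl2, rt) gives (E)-6-{[(4R)-2,2-dimethyl-1,3-dioxolan-4-yl]methoxy}hex-2-enal F8.
- A Horner–Wadsworth–Emmons reaction with triethyl phosphonoacetate under Masamune–Roush conditions (LiCl, DBU, MeCN, rt) gives 9.

**Further compounds**
F1 | step 8 | 1-O-[(4E,6E)-8-bromoocta-4,6-dienyl]-2,3-O-isopropylidene-sn-glycerol | BrC/C=C/C=C/CCCOC[C@H](CO1)OC1(C)C
F2 | step 8 | diethyl [(2E,4E)-8-{[(4R)-2,2-dimethyl-1,3-dioxolan-4-yl]methoxy}octa-2,4-dienyl]phosphonate | CCOP(=O)(OCC)C/C=C/C=C/CCCOC[C@H](CO1)OC1(C)C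
F3 | step 13 | 3-O-acetyl-1-O-[(4E,6E,8E)-dodeca-4,6,8-trienyl]-sn-glycerol | CCC/C=C/C=C/C=C/CCCOC[C@H](COC(C)=O)O
F4 | step 13 | 3-O-acetyl-2-O-[4-(tert-butyldimethylsilyloxy)benzoyl]-1-O-[(4E,6E,8E)-dodeca-4,6,8-trienyl]-sn-glycerol | CCC/C=C/C=C/C=C/CCCOC[C@H](COC(C)=O)OC(=O)c1ccc(O[Si](C)(C)C(C)(C)C)cc1
F5 | step 13 | 3-O-acetyl-1-O-[(4E,6E,8E)-dodeca-4,6,8-trienyl]-2-O-(4-hydroxybenzoyl)-sn-glycerol | CCC/C=C/C=C/C=C/CCCOC[C@H](COC(C)=O)OC(=O)c1ccc(O)cc1
F6 | step 3 | ethyl (E)-6-{[(4R)-2,2-dimethyl-1,3-dioxolan-4-yl]methoxy}hex-2-enoate | CCOC(=O)/C=C/CCCOC[C@H](CO1)OC1(C)C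
F7 | step 3 | (E)-6-{[(4R)-2,2-dimethyl-1,3-dioxolan-4-yl]methoxy}hex-2-en-1-ol | OC/C=C/CCCOC[C@H](CO1)OC1(C)C
F8 | step 3 | (E)-6-{[(4R)-2,2-dimethyl-1,3-dioxolan-4-yl]methoxy}hex-2-enal | O=C/C=C/CCCOC[C@H](CO1)OC1(C)C
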